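The synthesis cuts ring C at three bonds around its lone carbonyl carbon. C4 sits between C4a of ring A and the C3–C2 unit that carries ring B, and O1 hangs on C8a next to C4a. C4 can therefore be carbon monoxide, C4a/O1 an ortho-iodophenol unit, and C3–C2 a terminal arylacetylene. One palladium-catalysed carbonylative alkynylation with in-flask 6-endo closure forms C4a–C4, C4–C3 and O1–C2 and delivers the whole flavone skeleton. Its precursors are an O-acetylated 2-iodo-3,5-bis(silyloxy)phenol, made from symmetric phloroglucinol, and a 3-silyloxy-4-prenyloxyphenylacetylene. C2, the only stereocentre, is set afterwards by ligand-controlled copper hydride conjugate reduction. Buffered fluoride then frees the three phenols.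

Key step: step 7

Assumption: (S)-DTBM-SEGPHOS is written for the ligand antipode that directs hydride to the Re face of C2 (2S product); the sense of induction is to be verified on the first run by chiral HPLC and ECD, and the equally available (R)-ligand is used if it proves opposite.

Protecting-group design (TIPS = triisopropylsilyl, prenyl = 3-methylbut-2-enyl):
- **TIPS ethers:** O5 and O7 become vinylogous silyl esters once the pyranone exists and must outlast a secondary amine. They still leave with buffered fluoride.
- **Acetate at the future O1:** the amine removes it in the flask.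
- **Order on ring B:** the alkyne is made before the phenol is silylated.

**Route**

Step 1
Reactants: 1 phloroglucinol (anhydrous)
Product: 2 3,5-bis(triisopropylsilyloxy)phenol
Conditions: TIPSCl (2.0 equiv), imidazole (4.5 equiv), DMF, 0 °C → rt; chromatography
Reagents that add atoms: triisopropylsilyl chloride, CC(C)[Si](Cl)(C(C)C)C(C)C
Why: Imidazole-promoted O-silylation of a threefold-symmetric triol is a statistical reaction in which two equivalents of the bulky chloride should make the bis-ether the main component, the large polarity gaps allow its separation, and the mono- and tris-ethers can be fed back.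

Step 2
Reactants: 2 3,5-bis(triisopropylsilyloxy)phenol
Product: 3 2-iodo-3,5-bis(triisopropylsilyloxy)phenol
Conditions: NIS (1.0 equiv), CH2Cl2, −40 → 0 °C, dark
Reagents that add atoms: N-iodosuccinimide, O=C1CCC(=O)N1I
Why: Electrophilic aromatic iodination of a strongly activated ring, in which the equivalent positions C2/C6 lie next to the small free hydroxyl whereas C4 is walled in by two TIPSO groups, so that one equivalent of NIS at low temperature should stop at the 2-iodide.

Step 3
Reactants: 3 2-iodo-3,5-bis(triisopropylsilyloxy)phenol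
Product: 4 2-iodo-3,5-bis(triisopropylsilyloxy)phenyl acetate
Conditions: Ac2O (1.5 equiv), pyridine, 0 °C → rt
Reagents that add atoms: acetic anhydride, CC(=O)OC(C)=O
Why: Routine O-acetylation of the only free phenol, which turns the acid- and light-sensitive electron-rich iodophenol into a storable aryl iodide that should add to Pd(0) faster and cannot cyclise before the carbonyl carbon is in place.

Step 4
Reactants: 5 3,4-dihydroxybenzaldehyde; 6 prenyl bromide (1.05 equiv)
Product: 7 3-hydroxy-4-(3-methylbut-2-enyloxy)benzaldehyde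
Conditions: NaHCO3 (1.5 equiv), DMF, 40 °C
Reagents that add atoms: prenyl bromide (6), CC(C)=CCBr
Why: Williamson ether synthesis under weak-base control, in which hydrogen carbonate ionises only the more acidic 4-OH (para to the formyl group), so that SN2 reaction with one equivalent of the primary allylic bromide should give the 4-O-prenyl ether and leave 3-OH free.

Step 5
Reactants: 7 3-hydroxy-4-(3-methylbut-2-enyloxy)benzaldehyde
Product: 8 5-ethynyl-2-(3-methylbut-2-enyloxy)phenol
Conditions: dimethyl (1-diazo-2-oxopropyl)phosphonate (1.3 equiv), K2CO3 (3 equiv), MeOH, 0 °C → rt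
Reagents that add atoms: dimethyl (1-diazo-2-oxopropyl)phosphonate, COP(=O)(OC)C(=[N+]=[N-])C(C)=O
Why: Seyferth–Gilbert homologation in its Ohira–Bestmann form (methanolysis to the diazomethylphosphonate anion, Horner–Wadsworth–Emmons-type olefination, loss of N2 and 1,2-hydride shift of the alkylidene carbene), which tolerates the phenoxide because it is meta to the aldehyde and is placed before silylation because carbonate in methanol would strip an aryl silyl ether.

Step 6
Reactants: 8 5-ethynyl-2-(3-methylbut-2-enyloxy)phenol
Product: 9 3-(triisopropylsilyloxy)-4-prenyloxyphenylacetylene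
Conditions: TIPSCl (1.2 equiv), imidazole (2.5 equiv), DMF, rt
Reagents that add atoms: triisopropylsilyl chloride, CC(C)[Si](Cl)(C(C)C)C(C)C
Why: Routine O-silylation of the single phenol, needed because a free phenol would capture the acyl–palladium intermediate of step 7 as an aryl ester and consume hydride in step 8, while the terminal alkyne and the prenyl ether are inert.

Step 7
Reactants: 4 2-iodo-3,5-bis(triisopropylsilyloxy)phenyl acetate; 9 3-(triisopropylsilyloxy)-4-prenyloxyphenylacetylene (1.2 equiv); 10 carbon monoxide
Product: 13 5,7,3'-tris-O-TIPS-4'-prenyloxyflavone, via acetoxy ynone 11 (not isolated), via hydroxy enaminone 12 (not isolated)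
Conditions: PdCl2(dppf) (5 mol %), CO (5 bar), Et2NH–THF 1:1, 55 °C, no copper salt
Reagents that add atoms: carbon monoxide (10), [C-]#[O+]
Why: Pd(0) inserts into the C–I bond of 4, the electron-rich aryl group migrates onto coordinated CO, and amine-assisted transfer of the alkynyl group of 9 followed by reductive elimination gives ynone 11 (C4a–C4 and C4–C3). This is the known carbonylative Sonogashira coupling/annulation of o-iodophenols or their acetates with terminal alkynes to flavones. Diethylamine then cleaves the acetate and adds to C2 of the ynone to give enaminone 12, and ring C closes when the freed phenol oxygen attacks C2 and expels the amine, a 6-endo closure (formally 6-endo-dig on the ynone, in practice 6-endo-trig addition–elimination) that forms O1–C2. No stereocentre is created. Carbonylation must outrun direct alkynylation, which CO pressure, the absence of copper and the fast migration of the trioxygenated aryl group secure, while the acetate keeps a directly coupled product from closing to a benzofuran and the two ortho substituents shield the acyl–palladium from aminolysis. 6-endo must outrun 5-exo (aurone) closure, which the enaminone secures because its C3 is no longer electrophilic; the moderate temperature and the hindered TIPS groups are meant to keep the silyl ethers and the allylic aryl ether intact.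

Step 8
Reactants: 13 5,7,3'-tris-O-TIPS-4'-prenyloxyflavone
Product: 15 (2S)-5,7,3'-tris-O-TIPS-4'-prenyloxyflavanone, via silyl enol ether 14 (not isolated)
Conditions: Cu(OAc)2·H2O (5 mol %), (S)-DTBM-SEGPHOS (5.5 mol %), (EtO)2MeSiH (3 equiv), toluene, 0 °C → rt; then sat. aq NH4Cl, THF
Reagents that add atoms: none
Why: Asymmetric copper hydride conjugate reduction (1,4-hydrosilylation, established for β,β-disubstituted cyclic enones and 2-substituted chromones), in which the C2-symmetric bisphosphine–CuH distinguishes the faces of the planar pyranone and delivers hydride to the Re face of C2 to set 2S, the 5-OTIPS group shields C4 against 1,2-attack, silane trapping as enol ether 14 guards against over-reduction and retro-oxa-Michael opening until the mild hydrolysis, and the unactivated trisubstituted prenyl alkene is not hydrocuprated.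

Step 9
Reactants: 15 (2S)-5,7,3'-tris-O-TIPS-4'-prenyloxyflavanone
Product: 16 monotesone A, (2S)-5,7,3'-trihydroxy-4'-prenyloxyflavanone
Conditions: TBAF (3.3 equiv), AcOH (4 equiv), THF, 0 °C
Reagents that add atoms: none
Why: Fluoride-induced cleavage of the three aryl silyl ethers, driven by Si–F bond formation, in which the acetic acid buffer protonates each phenoxide at once so that neither enolisation nor retro-oxa-Michael ring opening can scramble C2, and the acid-sensitive prenyl ether meets neither strong acid nor Lewis acid.

**Compound list**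

1 | phloroglucinol | Oc1cc(O)cc(O)c1 | starting material
2 | 3,5-bis(triisopropylsilyloxy)phenol | Oc1cc(O[Si](C(C)C)(C(C)C)C(C)C)cc(O[Si](C(C)C)(C(C)C)C(C)C)c1 | intermediate
3 | 2-iodo-3,5-bis(triisopropylsilyloxy)phenol | Oc1cc(O[Si](C(C)C)(C(C)C)C(C)C)cc(O[Si](C(C)C)(C(C)C)C(C)C)c1I | intermediate
4 | 2-iodo-3,5-bis(triisopropylsilyloxy)phenyl acetate | CC(=O)Oc1cc(O[Si](C(C)C)(C(C)C)C(C)C)cc(O[Si](C(C)C)(C(C)C)C(C)C)c1I | intermediate
5 | 3,4-dihydroxybenzaldehyde | O=Cc1ccc(O)c(O)c1 | starting material
6 | prenyl bromide (1-bromo-3-methylbut-2-ene) | CC(C)=CCBr | starting material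
7 | 3-hydroxy-4-(3-methylbut-2-enyloxy)benzaldehyde | CC(C)=CCOc1ccc(C=O)cc1O | intermediate
8 | 5-ethynyl-2-(3-methylbut-2-enyloxy)phenol | CC(C)=CCOc1ccc(C#C)cc1O | intermediate
9 | 3-(triisopropylsilyloxy)-4-prenyloxyphenylacetylene | CC(C)=CCOc1ccc(C#C)cc1O[Si](C(C)C)(C(C)C)C(C)C | intermediate
10 | carbon monoxide | [C-]#[O+] | starting material
11 | 1-[2-acetoxy-4,6-bis(triisopropylsilyloxy)phenyl]-3-[4-prenyloxy-3-(triisopropylsilyloxy)phenyl]prop-2-yn-1-one | CC(=O)Oc1cc(O[Si](C(C)C)(C(C)C)C(C)C)cc(O[Si](C(C)C)(C(C)C)C(C)C)c1C(=O)C#Cc1ccc(OCC=C(C)C)c(O[Si](C(C)C)(C(C)C)C(C)C)c1 | intermediate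
12 | 3-(diethylamino)-1-[2-hydroxy-4,6-bis(triisopropylsilyloxy)phenyl]-3-[4-prenyloxy-3-(triisopropylsilyloxy)phenyl]prop-2-en-1-one (push–pull alkene, geometry not fixed) | CCN(CC)C(=CC(=O)c1c(O)cc(O[Si](C(C)C)(C(C)C)C(C)C)cc1O[Si](C(C)C)(C(C)C)C(C)C)c1ccc(OCC=C(C)C)c(O[Si](C(C)C)(C(C)C)C(C)C)c1 | intermediate
13 | 5,7-bis(triisopropylsilyloxy)-2-[4-prenyloxy-3-(triisopropylsilyloxy)phenyl]-4H-chromen-4-one | CC(C)=CCOc1ccc(-c2cc(=O)c3c(O[Si](C(C)C)(C(C)C)C(C)C)cc(O[Si](C(C)C)(C(C)C)C(C)C)cc3o2)cc1O[Si](C(C)C)(C(C)C)C(C)C | intermediate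
14 | (2S)-4-[diethoxy(methyl)silyloxy]-5,7-bis(triisopropylsilyloxy)-2-[4-prenyloxy-3-(triisopropylsilyloxy)phenyl]-2H-chromene | CC(C)=CCOc1ccc([C@@H]2C=C(O[Si](C)(OCC)OCC)c3c(O[Si](C(C)C)(C(C)C)C(C)C)cc(O[Si](C(C)C)(C(C)C)C(C)C)cc3O2)cc1O[Si](C(C)C)(C(C)C)C(C)C | intermediate
15 | (2S)-5,7-bis(triisopropylsilyloxy)-2-[4-prenyloxy-3-(triisopropylsilyloxy)phenyl]chroman-4-one | CC(C)=CCOc1ccc([C@@H]2CC(=O)c3c(O[Si](C(C)C)(C(C)C)C(C)C)cc(O[Si](C(C)C)(C(C)C)C(C)C)cc3O2)cc1O[Si](C(C)C)(C(C)C)C(C)C | intermediate
16 | monotesone A, (2S)-5,7-dihydroxy-2-[3-hydroxy-4-(3-methylbut-2-enyloxy)phenyl]chroman-4-one | CC(C)=CCOc1ccc([C@@H]2CC(=O)c3c(O)cc(O)cc3O2)cc1O | target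

**Totals**

Total step count: 9.
Longest linear sequence: 6 steps (1, 2, 3, 7, 8, 9 from phloroglucinol; equally 4, 5, 6, 7, 8, 9 from 3,4-dihydroxybenzaldehyde).

**Steps most likely to fail**

Step 7. Oxidative addition at the doubly ortho-flanked C–I bond may be slow. Direct alkynylation, amine capture of the acyl–palladium, palladium-induced ionisation of the allylic aryl ether or silyl loss could then take over.

The fallback builds the ynone without palladium or CO gas and sets out from 9 and 3. Alkyne 9 is deprotonated (n-BuLi, THF, −78 °C) and acylated with N-methoxy-N-methylcarbamoyl chloride. This gives the Weinreb ynamide N-methoxy-N-methyl-3-[4-prenyloxy-3-(triisopropylsilyloxy)phenyl]prop-2-ynamide F1. Iodophenol 3 is converted to its magnesium phenoxide (MeMgCl, LiCl, THF, −20 °C) and subjected to iodine–magnesium exchange (i-PrMgCl, −20 °C → rt). The aryl Grignard reagent is added to F1 (Weinreb ketone synthesis). A mild acidic quench should give the o-hydroxyaryl ynone 1-[2-hydroxy-4,6-bis(triisopropylsilyloxy)phenyl]-3-[4-prenyloxy-3-(triisopropylsilyloxy)phenyl]prop-2-yn-1-one F2. Et2NH in THF at 40 °C closes it through 12, and the route is rejoined at 13.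

Step 8. Several processes threaten this step:
- Hydride transfer to the electron-rich, β-aryl vinylogous ester may be sluggish.
- Facial selectivity may be poor.
- The copper enolate may open by retro-oxa-Michael reaction and be reduced further.
- 1,2-over-reduction may intervene.

The fallback replaces asymmetric induction by non-selective reduction plus catalytic kinetic resolution and sets out from 13. L-Selectride (THF, −78 °C, AcOH quench) should give the racemic flavanone rac-5,7,3'-tris-O-TIPS-4'-prenyloxyflavanone F3. Ring opening is harmless here because re-closure gives the same racemate. Noyori asymmetric transfer hydrogenation follows with RuCl[(R,R)-TsDPEN](p-cymene), HCO2H/Et3N 5:2, EtOAc, rt, stopped slightly past half conversion. It should reduce the (2R)-enantiomer faster to the cis-alcohol (2R,4R)-5,7,3'-tris-O-TIPS-4'-prenyloxyflavan-4-ol F4. The (2S)-ketone is left behind and separated by chromatography, and the route is rejoined at 15.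

Step 2. Positional control may be incomplete, a second iodination may occur, or iodine may be lost on acidic silica.

The fallback relies on symmetry instead of steric shielding, bypasses steps 1–3 and sets out from 1. I2/NaHCO3 in THF–H2O at 0 °C can give only one mono-iodide, 2-iodobenzene-1,3,5-triol F5. Ac2O in pyridine gives 2-iodobenzene-1,3,5-triyl triacetate F6. F6, 9 and 10 are combined under the conditions of step 7 with a larger excess of Et2NH. Either ortho oxygen closes to the same ring and all acetates are aminolysed, which should give 5,7-dihydroxy-3'-O-TIPS-4'-prenyloxyflavone F7. TIPSOTf and 2,6-lutidine in CH2Cl2 then silylate O7 and the chelated O5, and the route is rejoined at 13.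

**Further compounds**

F1 | step 7 | N-methoxy-N-methyl-3-[4-prenyloxy-3-(triisopropylsilyloxy)phenyl]prop-2-ynamide | CON(C)C(=O)C#Cc1ccc(OCC=C(C)C)c(O[Si](C(C)C)(C(C)C)C(C)C)c1
F2 | step 7 | 1-[2-hydroxy-4,6-bis(triisopropylsilyloxy)phenyl]-3-[4-prenyloxy-3-(triisopropylsilyloxy)phenyl]prop-2-yn-1-one | O=C(C#Cc1ccc(OCC=C(C)C)c(O[Si](C(C)C)(C(C)C)C(C)C)c1)c1c(O)cc(O[Si](C(C)C)(C(C)C)C(C)C)cc1O[Si](C(C)C)(C(C)C)C(C)C
F3 | step 8 | rac-5,7,3'-tris-O-TIPS-4'-prenyloxyflavanone | CC(C)=CCOc1ccc(C2CC(=O)c3c(O[Si](C(C)C)(C(C)C)C(C)C)cc(O[Si](C(C)C)(C(C)C)C(C)C)cc3O2)cc1O[Si](C(C)C)(C(C)C)C(C)C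
F4 | step 8 | (2R,4R)-5,7,3'-tris-O-TIPS-4'-prenyloxyflavan-4-ol (2,4-cis) | CC(C)=CCOc1ccc([C@H]2C[C@@H](O)c3c(O[Si](C(C)C)(C(C)C)C(C)C)cc(O[Si](C(C)C)(C(C)C)C(C)C)cc3O2)cc1O[Si](C(C)C)(C(C)C)C(C)C
F5 | step 2 | 2-iodobenzene-1,3,5-triol | Oc1cc(O)c(I)c(O)c1
F6 | step 2 | 2-iodobenzene-1,3,5-triyl triacetate | CC(=O)Oc1cc(OC(C)=O)c(I)c(OC(C)=O)c1
F7 | step 2 | 5,7-dihydroxy-2-[4-prenyloxy-3-(triisopropylsilyloxy)phenyl]-4H-chromen-4-one | CC(C)=CCOc1ccc(-c2cc(=O)c3c(O)cc(O)cc3o2)cc1O[Si](C(C)C)(C(C)C)C(C)C
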